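**Plan**

- Ring numbering used below: cyclohexene C1 (quaternary: CH3 and the styryl arm), C2, C3, C4 (=C–CH3), C5 (=CH), C6 (CH–aryl).
- Enabling feature: the aryl carbon on C6 is C8 of a 7-methoxycoumarin, flanked by the oxygen-bearing carbons C7 and C8a, which is where 1,3-dimethoxybenzene lithiates; the C1 methyl is trans to this aryl group, the pattern left when a carbon nucleophile and then a carbon electrophile add across a C1=C6 bond.
- Retrosynthesis: cut the aryl–CH= bond of the E-styrene; open the pyranone ring of the C6-bound coumarin (C3=C4 and O1–C2) back to a 2,6-dimethoxyphenyl group; take the vinyl group back to an oxazoline carbon; cut C6–aryl and C1–CH3 together.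
- Forward: the six-membered carbocycle is bought as 4-methylcyclohex-3-ene-1-carboxylic acid and is never closed; oxazoline formation and dehydrogenation give a dienyl oxazoline; one flask adds aryl and methyl; the carbon arm becomes CHO, then vinyl; the pyranone ring is closed; the second coumarin (from umbelliferone) is joined last.
- Stereochemistry: C6 from the (R)-tert-leucinol-derived oxazoline, C1 from C6 (methylation anti to the aryl group), the E-alkene from syn β-hydride elimination in the Heck step.

Key step: step 5

Assumption on the chemistry: the aryl group is taken to enter the diene face opposite the tert-butyl group of the nitrogen-coordinated s-cis oxazoline; on this model the (R)-auxiliary leads to the (1R,6R) target (C1, C6 as numbered above), and racemic acid 1 is acceptable because its stereocentre is destroyed in step 4.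

**Route**

Step 1
Reactants: 1 4-methylcyclohex-3-ene-1-carboxylic acid (racemic); 2 (R)-tert-leucinol [(2R)-2-amino-3,3-dimethylbutan-1-ol]
Product: 3 N-[(2R)-1-hydroxy-3,3-dimethylbutan-2-yl]-4-methylcyclohex-3-ene-1-carboxamide (two epimers at the ring carbon)
Conditions: DCC, HOBt (cat.), CH2Cl2, 0 °C to rt
Reagents that add atoms: none
Why: Carbodiimide-mediated amide coupling: the primary amine of 2 is far more nucleophilic than its hydroxyl group toward the activated ester, so the hydroxy amide should form without protection, and the epimeric mixture at the ring carbon is of no consequence because that centre becomes sp2 in step 4.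

Step 2
Reactants: 3 hydroxy amide
Product: 5 (4R)-4-tert-butyl-2-(4-methylcyclohex-3-en-1-yl)-4,5-dihydro-1,3-oxazole (two epimers at the ring carbon), via mesylate 4 (not isolated)
Conditions: MsCl, Et3N, CH2Cl2, 0 °C to reflux
Reagents that add atoms: none
Why: Cyclodehydration of a β-hydroxy amide to a 2-oxazoline: O-mesylation to 4 followed by intramolecular SN2 displacement at the primary carbon by the amide oxygen should close the heterocycle without touching the tert-butyl-bearing stereocentre.

Step 3
Reactants: 5 cyclohexenyl oxazoline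
Product: 7 (4R)-4-tert-butyl-2-[4-methyl-1-(phenylselanyl)cyclohex-3-en-1-yl]-4,5-dihydro-1,3-oxazole (two epimers), via lithium azaenolate 6 (not isolated)
Conditions: LiN(iPr)2, THF, −78 °C; PhSeBr, −78 to 0 °C
Reagents that add atoms: benzeneselenenyl bromide, Br[Se]c1ccccc1
Why: α-Selenenylation of a lithium azaenolate: the C–H next to the oxazoline is the most acidic site of 5, and azaenolate 6 should be trapped at carbon by PhSeBr to give the tertiary selenide.

Step 4
Reactants: 7 selenide
Product: 9 (4R)-4-tert-butyl-2-(4-methylcyclohexa-1,3-dien-1-yl)-4,5-dihydro-1,3-oxazole, via selenoxide 8 (not isolated)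
Conditions: mCPBA (1.0 equiv), CH2Cl2, −78 °C; i-Pr2NH, −78 °C to rt; DBU (cat.), rt; argon
Reagents that add atoms: none
Why: Selenoxide syn-elimination: the selenide is oxidised at −78 °C faster than the alkene, selenoxide 8 fragments on warming toward the allylic ring CH2 to give the conjugated diene, and DBU should convert any skipped 1,4-diene formed by elimination toward the other CH2 into the same linearly conjugated isomer through the azaenolate-stabilised γ-anion.

Step 5
Reactants: 9 dienyl oxazoline; 10 1,3-dimethoxybenzene; 11 iodomethane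
Product: 14 (4R)-4-tert-butyl-2-[(1S,2S)-2-(2,6-dimethoxyphenyl)-1,4-dimethylcyclohex-3-en-1-yl]-4,5-dihydro-1,3-oxazole (aryl cis to oxazoline; C1 methyl trans to aryl), via 2,6-dimethoxyphenyllithium 12 (not isolated), via lithium azaenolate 13 (not isolated)
Conditions: 10, n-BuLi, THF, 0 °C to rt; then 9, THF, −78 to −30 °C; then MeI, −78 °C to rt
Reagents that add atoms: iodomethane 11, CI
Why: Aryllithium 12, formed by lithiation of 10 between its two methoxy groups, coordinates the oxazoline nitrogen of 9 in the s-cis N=C–C1=C6 conformer and transfers its aryl group to C6 through a six-membered array, giving lithium azaenolate 13, which iodomethane methylates at C1. The closest known reaction type is the tandem organolithium conjugate addition–alkyl halide trapping of chiral 4-substituted 2-(1-naphthyl)- and 2-alkenyl-2-oxazolines; no ring is closed. C6 is set by the auxiliary: the tert-butyl group on C4 of the (4R)-oxazoline shields one face of the planar azadiene, so the nitrogen-bound aryllithium delivers the aryl group to the opposite face. C1 is set by C6: iodomethane approaches the azaenolate anti to the new, bulky aryl group, leaving CH3 trans and the oxazoline carbon cis to the aryl group. The step needs 1,4- rather than 1,6-addition and addition rather than deprotonation of the C3 methylene; the first is secured by nitrogen-directed delivery, which reaches only C6, and by the methyl group on the δ-carbon C4, the second by low temperature and the lower basicity of an aryllithium compared with an alkyllithium.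

Step 6
Reactants: 14 arylated, methylated oxazoline
Product: 17 (1S,2S)-2-(2,6-dimethoxyphenyl)-1,4-dimethylcyclohex-3-ene-1-carbaldehyde, via N-methyloxazolinium triflate 15 (not isolated), via N-methyloxazolidine 16 (not isolated)
Conditions: MeOTf, CH2Cl2, rt; NaBH4, THF/MeOH, 0 °C; oxalic acid, THF/H2O, rt
Reagents that add atoms: water, O
Why: Unmasking of a 2-oxazoline to an aldehyde by N-methylation, hydride reduction of the oxazolinium salt and mild acid hydrolysis of the N-methyloxazolidine, a sequence that tolerates a quaternary α-carbon; since that carbon bears no hydrogen, neither stereocentre can epimerise.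

Step 7
Reactants: 17 aldehyde
Product: 18 2-[(1R,6R)-6-ethenyl-3,6-dimethylcyclohex-2-en-1-yl]-1,3-dimethoxybenzene
Conditions: Ph3PCH3Br, KOtBu, THF, 0 °C to rt
Reagents that add atoms: methyltriphenylphosphonium bromide, C[P+](c1ccccc1)(c1ccccc1)c1ccccc1.[Br-]
Why: Wittig methylenation with the unstabilised ylide, which is reliable for hindered non-enolisable aldehydes; no stereocentre is affected (the change of descriptors from 17 to 18 reflects only the new substituent priorities).

Step 8
Reactants: 18 vinyl dimethoxyarene
Product: 19 2-[(1R,6R)-6-ethenyl-3,6-dimethylcyclohex-2-en-1-yl]-3-methoxyphenol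
Conditions: NaSEt, DMF, 140 °C; then 1 M HCl, 0 °C
Reagents that add atoms: none
Why: Nucleophilic O-demethylation of an aryl methyl ether by thiolate (SN2 at the methyl carbon): the two methoxy groups are equivalent by the local symmetry of the aryl ring and the phenoxide formed shuts down a second cleavage, so one phenol should result, while cold dilute acid in the work-up avoids addition of the phenol to the ring alkene.

Step 9
Reactants: 19 phenol
Product: 21 3-[(1R,6R)-6-ethenyl-3,6-dimethylcyclohex-2-en-1-yl]-2-hydroxy-4-methoxybenzaldehyde, via hydroxymethylphenol 20 (not isolated)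
Conditions: MgCl2, Et3N, (CH2O)n, MeCN, reflux; then 1 M HCl, 0 °C
Reagents that add atoms: paraformaldehyde (as formaldehyde), C=O
Why: Magnesium-mediated ortho-formylation of a phenol: the magnesium phenoxide directs formaldehyde to the only free ortho position to give benzylic alcohol 20, which is oxidised in the flask by hydride transfer to a second formaldehyde.

Step 10
Reactants: 21 salicylaldehyde
Product: 23 8-[(1R,6R)-6-ethenyl-3,6-dimethylcyclohex-2-en-1-yl]-7-methoxy-2H-chromen-2-one, via phosphoranylideneacetate 22 (not isolated)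
Conditions: Ph3P=C=C=O, toluene, reflux
Reagents that add atoms: (triphenylphosphoranylidene)ketene, O=C=C=P(c1ccccc1)(c1ccccc1)c1ccccc1
Why: Addition–intramolecular Wittig cascade: the phenol adds across the ketenylidene ylide to give ester ylide 22, which olefinates the neighbouring aldehyde within the ring and so delivers the cis-configured lactone (the 2H-chromen-2-one) at a temperature that should leave the 1,5-diene unit untouched.

Step 11
Reactants: 24 umbelliferone (7-hydroxy-2H-chromen-2-one)
Product: 25 7-hydroxy-8-iodo-2H-chromen-2-one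
Conditions: I2, KI, aq. NH3, 0 °C to rt; then aq. HCl
Reagents that add atoms: iodine, II
Why: Electrophilic aromatic iodination of the phenoxide, which in 7-hydroxycoumarins takes place at C8, the position ortho to the phenoxide oxygen and next to the carbon carrying the ring oxygen.

Step 12
Reactants: 25 iodophenol; 11 iodomethane
Product: 26 8-iodo-7-methoxy-2H-chromen-2-one
Conditions: MeI, K2CO3, acetone, reflux
Reagents that add atoms: iodomethane 11, CI
Why: Williamson O-methylation of the phenol with a carbonate base mild enough to leave the lactone closed.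

Step 13
Reactants: 23 vinyl coumarin; 26 8-iodo-7-methoxycoumarin
Product: 27 7-methoxy-8-[(E)-2-[(1R,2R)-2-(7-methoxy-2-oxo-2H-chromen-8-yl)-1,4-dimethylcyclohex-3-en-1-yl]ethenyl]-2H-chromen-2-one (target)
Conditions: Pd(OAc)2 (10 mol %), n-Bu4NCl, NaHCO3, DMF, 80 °C
Reagents that add atoms: none
Why: Mizoroki–Heck reaction under ligand-free phase-transfer conditions: zerovalent palladium formed in the flask inserts into the C–I bond of 26, the arylpalladium species adds to the terminal carbon of the monosubstituted alkene of 23, and syn β-hydride elimination, possible only from the benzylic CH2 because the other neighbour is the quaternary C1, should give the E-styrene without touching the trisubstituted ring alkene, the coumarin C3=C4 bonds or either stereocentre.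

**Compound list**

1 | 4-methylcyclohex-3-ene-1-carboxylic acid (racemic) | CC1=CCC(CC1)C(=O)O | starting material
2 | (R)-tert-leucinol, (2R)-2-amino-3,3-dimethylbutan-1-ol | CC(C)(C)[C@@H](N)CO | starting material
3 | N-[(2R)-1-hydroxy-3,3-dimethylbutan-2-yl]-4-methylcyclohex-3-ene-1-carboxamide (epimers at the ring carbon) | CC1=CCC(CC1)C(=O)N[C@@H](CO)C(C)(C)C | intermediate
4 | (2R)-3,3-dimethyl-2-[(4-methylcyclohex-3-ene-1-carbonyl)amino]butyl methanesulfonate (formed in the flask) | CC1=CCC(CC1)C(=O)N[C@@H](COS(C)(=O)=O)C(C)(C)C | intermediate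
5 | (4R)-4-tert-butyl-2-(4-methylcyclohex-3-en-1-yl)-4,5-dihydro-1,3-oxazole (epimers at the ring carbon) | CC(C)(C)[C@@H]1COC(=N1)C1CCC(C)=CC1 | intermediate
6 | (4R)-4-tert-butyl-3-lithio-2-(4-methylcyclohex-3-en-1-ylidene)-1,3-oxazolidine, lithium azaenolate of 5 (formed in the flask) | CC(C)(C)[C@@H]1COC(=C2CCC(C)=CC2)N1[Li] | intermediate
7 | (4R)-4-tert-butyl-2-[4-methyl-1-(phenylselanyl)cyclohex-3-en-1-yl]-4,5-dihydro-1,3-oxazole (epimers) | CC(C)(C)[C@@H]1COC(=N1)C1(CCC(C)=CC1)[Se]c1ccccc1 | intermediate
8 | (4R)-4-tert-butyl-2-[4-methyl-1-(phenylseleninyl)cyclohex-3-en-1-yl]-4,5-dihydro-1,3-oxazole (formed in the flask) | CC(C)(C)[C@@H]1COC(=N1)C1(CCC(C)=CC1)[Se](=O)c1ccccc1 | intermediate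
9 | (4R)-4-tert-butyl-2-(4-methylcyclohexa-1,3-dien-1-yl)-4,5-dihydro-1,3-oxazole | CC(C)(C)[C@@H]1COC(=N1)C1=CC=C(C)CC1 | intermediate
10 | 1,3-dimethoxybenzene | COc1cccc(OC)c1 | starting material
11 | iodomethane | CI | starting material
12 | 2,6-dimethoxyphenyllithium (formed in the flask) | [Li]c1c(OC)cccc1OC | intermediate
13 | (4R)-4-tert-butyl-2-[(2S)-2-(2,6-dimethoxyphenyl)-4-methylcyclohex-3-en-1-ylidene]-3-lithio-1,3-oxazolidine, lithium azaenolate (formed in the flask) | CC(C)(C)[C@@H]1COC(=C2CCC(C)=C[C@H]2c2c(OC)cccc2OC)N1[Li] | intermediate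
14 | (4R)-4-tert-butyl-2-[(1S,2S)-2-(2,6-dimethoxyphenyl)-1,4-dimethylcyclohex-3-en-1-yl]-4,5-dihydro-1,3-oxazole | CC(C)(C)[C@@H]1COC(=N1)[C@@]1(C)CCC(C)=C[C@H]1c1c(OC)cccc1OC | intermediate
15 | (4R)-4-tert-butyl-2-[(1S,2S)-2-(2,6-dimethoxyphenyl)-1,4-dimethylcyclohex-3-en-1-yl]-3-methyl-4,5-dihydro-1,3-oxazol-3-ium trifluoromethanesulfonate (formed in the flask) | CC(C)(C)[C@@H]1COC(=[N+]1C)[C@@]1(C)CCC(C)=C[C@H]1c1c(OC)cccc1OC.[O-]S(=O)(=O)C(F)(F)F | intermediate
16 | (4R)-4-tert-butyl-2-[(1S,2S)-2-(2,6-dimethoxyphenyl)-1,4-dimethylcyclohex-3-en-1-yl]-3-methyl-1,3-oxazolidine (epimers at C2 of the oxazolidine; formed in the flask) | CC(C)(C)[C@@H]1COC(N1C)[C@@]1(C)CCC(C)=C[C@H]1c1c(OC)cccc1OC | intermediate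
17 | (1S,2S)-2-(2,6-dimethoxyphenyl)-1,4-dimethylcyclohex-3-ene-1-carbaldehyde | O=C[C@@]1(C)CCC(C)=C[C@H]1c1c(OC)cccc1OC | intermediate
18 | 2-[(1R,6R)-6-ethenyl-3,6-dimethylcyclohex-2-en-1-yl]-1,3-dimethoxybenzene | C=C[C@@]1(C)CCC(C)=C[C@H]1c1c(OC)cccc1OC | intermediate
19 | 2-[(1R,6R)-6-ethenyl-3,6-dimethylcyclohex-2-en-1-yl]-3-methoxyphenol | C=C[C@@]1(C)CCC(C)=C[C@H]1c1c(O)cccc1OC | intermediate
20 | 2-[(1R,6R)-6-ethenyl-3,6-dimethylcyclohex-2-en-1-yl]-6-(hydroxymethyl)-3-methoxyphenol (formed in the flask) | C=C[C@@]1(C)CCC(C)=C[C@H]1c1c(O)c(CO)ccc1OC | intermediate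
21 | 3-[(1R,6R)-6-ethenyl-3,6-dimethylcyclohex-2-en-1-yl]-2-hydroxy-4-methoxybenzaldehyde | C=C[C@@]1(C)CCC(C)=C[C@H]1c1c(O)c(C=O)ccc1OC | intermediate
22 | 2-[(1R,6R)-6-ethenyl-3,6-dimethylcyclohex-2-en-1-yl]-6-formyl-3-methoxyphenyl (triphenylphosphoranylidene)acetate (formed in the flask) | C=C[C@@]1(C)CCC(C)=C[C@H]1c1c(OC(=O)C=P(c2ccccc2)(c2ccccc2)c2ccccc2)c(C=O)ccc1OC | intermediate
23 | 8-[(1R,6R)-6-ethenyl-3,6-dimethylcyclohex-2-en-1-yl]-7-methoxy-2H-chromen-2-one | C=C[C@@]1(C)CCC(C)=C[C@H]1c1c(OC)ccc2ccc(=O)oc12 | intermediate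
24 | umbelliferone, 7-hydroxy-2H-chromen-2-one | Oc1ccc2ccc(=O)oc2c1 | starting material
25 | 7-hydroxy-8-iodo-2H-chromen-2-one | Oc1ccc2ccc(=O)oc2c1I | intermediate
26 | 8-iodo-7-methoxy-2H-chromen-2-one | COc1ccc2ccc(=O)oc2c1I | intermediate
27 | 7-methoxy-8-[(E)-2-[(1R,2R)-2-(7-methoxy-2-oxo-2H-chromen-8-yl)-1,4-dimethylcyclohex-3-en-1-yl]ethenyl]-2H-chromen-2-one | COc1ccc2ccc(=O)oc2c1/C=C/[C@@]1(C)CCC(C)=C[C@H]1c1c(OC)ccc2ccc(=O)oc12 | target

**Step count**

Total: 13 steps. Longest linear sequence: 11 steps (steps 1–10, then 13); the iodocoumarin branch is steps 11–12.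

**Steps most likely to fail**

1. Step 5. The hindered aryllithium may abstract a proton from the C3 allylic methylene instead of bonding to C6, or the aryl transfer may discriminate the two diene faces poorly. The fallback is a catalytic enantioselective Diels–Alder construction that sets out from 1,3-dimethoxybenzene 10 and rejoins the route at aldehyde 17, replacing steps 1–6. Lithiation of 10 (n-BuLi, THF) and formylation with DMF would give 2,6-dimethoxybenzaldehyde F1. Claisen–Schmidt condensation with acetone (aq. NaOH) would give (3E)-4-(2,6-dimethoxyphenyl)but-3-en-2-one F2, and Wittig methylenation (Ph3PCH3Br, KOtBu, THF) would give 2-[(1E)-3-methylbuta-1,3-dien-1-yl]-1,3-dimethoxybenzene F3. Cycloaddition of F3 with methacrolein, catalysed by a proline-derived B-(o-tolyl)oxazaborolidine activated with HN(SO2CF3)2 in CH2Cl2 at −78 °C, should form the C6–C1 and C3–C2 bonds. The aryl-bearing diene terminus should bond to the formyl-bearing carbon, since the 1-aryl and 3-methyl groups direct the same way. The formyl group should sit endo and hence cis to the aryl group, and the absolute sense would be chosen through the catalyst enantiomer, giving 17.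

2. Step 13. Migratory insertion between the doubly ortho-substituted arylpalladium species and the neopentyl-type vinyl group may be slow, so that reductive loss of iodine and catalyst decomposition outrun coupling. The fallback builds both coumarins at once; it sets out from aldehyde 17 and ends at target 27, replacing steps 7–13. Horner–Wadsworth–Emmons olefination of 17 with the potassium anion (KOtBu, THF) of diethyl [(2,6-dimethoxyphenyl)methyl]phosphonate F4 (from commercial 2,6-dimethoxybenzyl alcohol, P(OEt)3 and ZnI2) would give 2-[(E)-2-[(1R,2R)-2-(2,6-dimethoxyphenyl)-1,4-dimethylcyclohex-3-en-1-yl]ethenyl]-1,3-dimethoxybenzene F5. NaSEt in DMF would remove one methyl group from each of the two locally symmetric rings to give 2-[(E)-2-[(1R,2R)-2-(2-hydroxy-6-methoxyphenyl)-1,4-dimethylcyclohex-3-en-1-yl]ethenyl]-3-methoxyphenol F6. Twofold magnesium-mediated ortho-formylation (MgCl2, Et3N, paraformaldehyde) would give 3-[(E)-2-[(1R,2R)-2-(3-formyl-2-hydroxy-6-methoxyphenyl)-1,4-dimethylcyclohex-3-en-1-yl]ethenyl]-2-hydroxy-4-methoxybenzaldehyde F7. Twofold annulation with Ph3P=C=C=O in toluene would close both pyranone rings to give 27.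

3. Step 4. The electron-rich diene may be over-oxidised or epoxidised by selenium-derived peroxy species, or the cyclohexadiene may aromatise in air during the elimination. The fallback reaches the diene oxidation level by cycloaddition; it sets out from (R)-tert-leucinol 2 and rejoins the route at 9, replacing steps 1–4. Diels–Alder reaction of isoprene with propiolic acid would give 4-methylcyclohexa-1,4-diene-1-carboxylic acid F8, the 1,4-substituted adduct, purified by crystallisation. DCC coupling with 2 would give N-[(2R)-1-hydroxy-3,3-dimethylbutan-2-yl]-4-methylcyclohexa-1,4-diene-1-carboxamide F9, and cyclodehydration (MsCl, Et3N) would give (4R)-4-tert-butyl-2-(4-methylcyclohexa-1,4-dien-1-yl)-4,5-dihydro-1,3-oxazole F10. A DBU-mediated prototropic shift of the skipped diene into conjugation would then give 9 without any oxidation.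

**Further compounds**

F1 | step 5 | 2,6-dimethoxybenzaldehyde | COc1cccc(OC)c1C=O
F2 | step 5 | (3E)-4-(2,6-dimethoxyphenyl)but-3-en-2-one | COc1cccc(OC)c1/C=C/C(C)=O
F3 | step 5 | 2-[(1E)-3-methylbuta-1,3-dien-1-yl]-1,3-dimethoxybenzene | COc1cccc(OC)c1/C=C/C(C)=C
F4 | step 13 | diethyl [(2,6-dimethoxyphenyl)methyl]phosphonate | CCOP(=O)(Cc1c(OC)cccc1OC)OCC
F5 | step 13 | 2-[(E)-2-[(1R,2R)-2-(2,6-dimethoxyphenyl)-1,4-dimethylcyclohex-3-en-1-yl]ethenyl]-1,3-dimethoxybenzene | COc1cccc(OC)c1/C=C/[C@@]1(C)CCC(C)=C[C@H]1c1c(OC)cccc1OC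
F6 | step 13 | 2-[(E)-2-[(1R,2R)-2-(2-hydroxy-6-methoxyphenyl)-1,4-dimethylcyclohex-3-en-1-yl]ethenyl]-3-methoxyphenol | COc1cccc(O)c1/C=C/[C@@]1(C)CCC(C)=C[C@H]1c1c(O)cccc1OC
F7 | step 13 | 3-[(E)-2-[(1R,2R)-2-(3-formyl-2-hydroxy-6-methoxyphenyl)-1,4-dimethylcyclohex-3-en-1-yl]ethenyl]-2-hydroxy-4-methoxybenzaldehyde | COc1ccc(C=O)c(O)c1/C=C/[C@@]1(C)CCC(C)=C[C@H]1c1c(O)c(C=O)ccc1OC
F8 | step 4 | 4-methylcyclohexa-1,4-diene-1-carboxylic acid | CC1=CCC(=CC1)C(=O)O
F9 | step 4 | N-[(2R)-1-hydroxy-3,3-dimethylbutan-2-yl]-4-methylcyclohexa-1,4-diene-1-carboxamide | CC1=CCC(=CC1)C(=O)N[C@@H](CO)C(C)(C)C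
F10 | step 4 | (4R)-4-tert-butyl-2-(4-methylcyclohexa-1,4-dien-1-yl)-4,5-dihydro-1,3-oxazole | CC(C)(C)[C@@H]1COC(=N1)C1=CCC(C)=CC1
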